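## The problem

The target is a trans-fused hydroazulene (guaiane numbering throughout: five-membered ring C1–C5, seven-membered ring C1 and C5–C10, C14 on C10, C15 on C4, isopropyl on C7) with seven stereocentres, read from the structure as 1R,3R,4S,5S,7R,8R,10S. H-1 and H-5 are anti; the 10-hydroxyl, the 8-veratroyloxy and the 7-isopropyl groups all lie on the face of H-5, and the 3,4-epoxide oxygen lies on the face of H-1. No stereocentre sits outside the rings, so control has to be relayed around the skeleton: C5 to C1 across the fusion, C1 to C10, then C10 to C8 and C7, and finally to the C3–C4 epoxide. Seven-membered rings give weak conformational control, so as many centres as possible should be set while the larger ring is still six-membered. Three features are fragile: the trisubstituted epoxide is acid-labile and placed for backside attack by the 10-hydroxyl, the aryl ester sits 1,3 to a free tertiary alcohol and can shift to it, and in any intermediate with a C8 ketone the C10 oxygen is β to the carbonyl, inviting retro-aldol cleavage when free and E1cB loss when protected. The feature that opens the chosen route is that C7 is a single carbon, carrying the isopropyl group, between the C6 methylene and the oxygenated C8. Removing it leaves a trans-fused cyclohexanone whose two α-methylenes differ sharply: C9 is next to the quaternary, oxygenated C10, while C6 is next to the C5 methine.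

## Retrosynthesis

**Epoxide and silyl ether last (25 from 24 from 23).** The two C–O bonds of the oxirane and the O–Si bond are cut first. The epoxide would not survive the Lewis acid of the ring expansion, so the C3–C4 alkene of 23 is carried as the only alkene and oxidised late. In 23 the three large groups (triethylsilyloxy, veratroyloxy, isopropyl) all sit on the H-5 face, so a peracid should enter from the H-1 face. The silyl group is kept until 24 because a free 10-hydroxyl lies under the other face of the cyclopentene and could direct the oxidant there.

**Ester (23 from 21 and 22).** The acyl C–O bond at O8 is cut. Late acylation keeps the ester away from organometallic reagents and from the basic reduction step. With O10 silylated, only one hydroxyl is free.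

**C8–H and the C7 configuration (21 from 20).** The carbinol hydrogen is removed, giving the C8 ketone 20. Equilibration of C7 alone is not trusted: with either configuration at C7 the isopropyl group can sit equatorially in one of the two twist-chairs open to the trans-fused ring, so no clear thermodynamic bias is expected. C7 and C8 are therefore set together. In 20 both flanking groups (C7 isopropyl, C10 silyloxy) shield the same face of the carbonyl, whereas with the 7S configuration they would shield opposite faces. A reduction run under conditions that epimerise C7 should therefore drain all of the ketone through 20, whatever composition at C7 the ring expansion delivers.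

**Key disconnection (20 from 15 and 18, through 19).** C7–C8 and C6–C7 are cut, excising the isopropyl-bearing carbon; the diazonium alkoxide 19 is the adduct that links the two halves. This is preferred over an aldol cut at C9–C10 (two methyl ketone partners, hence regiochemical ambiguity) and over building the seven-membered ring directly. The precursor 15 is a rigid trans-fused cyclohexanone on which C1, C5 and C10 are already fixed. The forward reaction must insert the carbon of 18 on the C6 side only, and only once.

**Diazoalkane (18 from 17 from 16).** The C=N2 unit is traced to the hydrazone of isobutyraldehyde 16. The non-stabilised diazoalkane must be made cold and used at once.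

**C10 methyl and oxidation-state adjustment (15 from 14 from 13 from 12 from 11).** The C10–CH3 bond is cut, giving ketone 11, in which the future C8 carbonyl is a silyl-protected alcohol. Addition of a methyl nucleophile to a locked chair gives predictable stereochemistry. The axial C8 silyloxy group reinforces equatorial attack and is then converted into the ketone (12 to 13 to 14) before O10 is silylated.

**Cyclopentene (11 from 10).** The C3=C4 bond is cut by ring-closing metathesis logic, giving an allyl group on C1 and an isopropenyl group on C5. Both sit equatorially and trans on a cyclohexanone, which is the geometry a trans-fused five-membered ring needs.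

**C1–C2 and C4–C5 (10 from 8).** Both bonds are cut in one operation, conjugate addition of an isopropenyl nucleophile followed by allylation of the enolate 9. The stereocentre of enone 8 is the carbon that later becomes the C8 carbonyl, so the controlling element costs nothing extra. It cannot be carried as a ketone because the enone would then be a phenol tautomer.

**Enone (8 from 7 from 5 from 4 from 3 from 2 from 1).** The ring alkene is cut by metathesis to the acyclic dienone 7 (through hemiaminal 6 from Weinreb amide 5). The silyloxy stereocentre is traced through ester 4, hydroxy ester 3 and epoxy ester 2 to the commercial chlorohydrin ester 1. All steps are standard functional-group changes on a single stereocentre.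

## Roads not taken

Alternative 1: The cut removes C1–C5, C2–C3 and C3–C4 at once, leading to the acyclic allenyne A1. In the forward direction [Rh(CO)2Cl]2 under carbonylative conditions couples the alkyne with the distal allene double bond and gives dienone A2 with both rings closed in one step.
- Merits: the highest ring-forming economy of the four plans. C7 and C8 are set in an open chain, where the isopropyl-bearing centre is never α to a ketone.
- Weak points: A2 has C1, C5 and C10 all sp2 and its oxygen at C3 instead of C10. The tetrasubstituted C4=C5 enone and the C1=C10 alkene must be reduced to a trans ring fusion. C10 must be hydrated with the correct configuration. The C3 carbonyl must be turned into the C3–C4 alkene. Each operation creates stereocentres on a flexible seven-membered ring, remote from C7 and C8.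
- Comparison: this road is better for ring construction and for C7. The chosen plan sets C1, C5 and C10 on a chair with reliable cyclohexanone chemistry, and pays with a longer linear front end and a C7 centre that must be fixed dynamically.

Alternative 2: The cut traces the C1–C5 bond back to the C5–C10 bond of a eudesmane-type cis-decalin, mesylate A3. Ionisation at C1 with antiperiplanar shift of C5 forms both the five- and seven-membered rings. The C8 ester carbonyl closes onto the C10 cation and aqueous work-up leaves the tertiary alcohol, giving A4.
- Merits: the shift is stereospecific at C1 and C5, and the 10-hydroxyl arrives cis to the ester in the same step. C4, C5, C7 and C8 are all set on a decalin chair, with the C7 isopropyl group fixed equatorially before any epimerisable ketone exists. In this respect it is stronger than the chosen plan.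
- Weak points: A3 is a six-stereocentre cis-decalin that needs the sulfonate antiperiplanar to the ring bond. The cation can lose a proton instead of being captured. Opening of the cyclic cation can leave the acyl group on either oxygen. A4 carries a C3 ketal and a saturated C4 methyl, so the C3–C4 epoxide still needs regioselective enolisation between C2 and C4 and several redox steps.
- Comparison: better for C7 and for joint control of C1, C5 and C10. The chosen plan offers a much simpler precursor, and its C3–C4 alkene is in place from the first ring closure.

Alternative 3: The cut removes C1–C5 and C5–C6, leading to aryl diazoketone A5, whose benzene ring already carries the isopropyl, methyl and methoxy groups. A rhodium carbene (for example from Rh2(O2CCF3)4) cyclopropanates the ipso–ortho bond, and electrocyclic opening gives azulenone A6.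
- Merits: the shortest access to a hydroazulene, from a cheap aromatic. C7 isopropyl, C8 oxygen and C10 methyl come ready-made.
- Weak points: the carbene must choose between the two ortho bonds. A6 has one stereocentre and is racemic unless a chiral carbene catalyst is used. Six further stereocentres must then be created by reducing three ring alkenes, hydrating C10 and adding the C4 methyl, all on a loose cycloheptatriene.
- Comparison: better in step count to the bicycle. The chosen plan introduces each stereocentre as the rings are built, from one chiral-pool centre.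

Key step: step 15

Assumption: guaiane locants are kept for every bicyclic intermediate so that atom numbers do not change along the route; "face of H-5" and "face of H-1" refer to the two faces of the trans-fused bicycle.

Step 1
Reactants: 1 ethyl (3R)-4-chloro-3-hydroxybutanoate
Product: 2 ethyl 2-[(2R)-oxiran-2-yl]acetate
Conditions: Ag2O, 1,2-dimethoxyethane, 60 °C
Reagents that add atoms: none
Why: Silver-assisted intramolecular Williamson closure of the chlorohydrin; non-basic conditions avoid elimination to the 4-hydroxycrotonate, and no bond to the stereocentre is broken.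

Step 2
Reactants: 2 ethyl 2-[(2R)-oxiran-2-yl]acetate
Product: 3 ethyl (3S)-3-hydroxyhex-5-enoate
Conditions: vinylmagnesium bromide, CuI (10 mol%), THF, −40 °C; aq. NH4Cl
Reagents that add atoms: vinylmagnesium bromide, C=C[Mg]Br
Why: Copper-catalysed Grignard opening of a terminal epoxide at its unsubstituted carbon (SN2), faster than attack on the ester at this temperature; the carbinol carbon is untouched and its descriptor changes only through the CIP ranking.

Step 3
Reactants: 3 ethyl (3S)-3-hydroxyhex-5-enoate
Product: 4 ethyl (3S)-3-[(tert-butyldimethylsilyl)oxy]hex-5-enoate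
Conditions: TBSCl, imidazole, DMF, rt
Reagents that add atoms: tert-butyldimethylsilyl chloride, CC(C)(C)[Si](C)(C)Cl
Why: Standard silylation of a secondary alcohol; the ether later serves as the anti-directing group in step 7.

Step 4
Reactants: 4 ethyl (3S)-3-[(tert-butyldimethylsilyl)oxy]hex-5-enoate
Product: 5 (3S)-3-[(tert-butyldimethylsilyl)oxy]-N-methoxy-N-methylhex-5-enamide
Conditions: MeNH(OMe)·HCl, i-PrMgCl, THF, −20 → 0 °C
Reagents that add atoms: N,O-dimethylhydroxylamine hydrochloride, CNOC.Cl
Why: Aminolysis of the ester by the magnesium amide gives the Weinreb amide; the low temperature avoids E1cB loss of the β-silyloxy group.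

Step 5
Reactants: 5 (3S)-3-[(tert-butyldimethylsilyl)oxy]-N-methoxy-N-methylhex-5-enamide
Product: 7 (5S)-5-[(tert-butyldimethylsilyl)oxy]octa-1,7-dien-3-one, via magnesium hemiaminal 6 (not isolated)
Conditions: vinylmagnesium bromide, THF, −78 → 0 °C; inverse quench into cold 1 M HCl
Reagents that add atoms: vinylmagnesium bromide, C=C[Mg]Br
Why: Weinreb ketone synthesis: the chelated adduct 6 stops at mono-addition and collapses to the vinyl ketone on acidic quench; the inverse quench prevents conjugate addition of the released hydroxylamine.

Step 6
Reactants: 7 (5S)-5-[(tert-butyldimethylsilyl)oxy]octa-1,7-dien-3-one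
Product: 8 (5S)-5-[(tert-butyldimethylsilyl)oxy]cyclohex-2-en-1-one
Conditions: RuCl2(=CHPh)(PCy3)(H2IMes) (second-generation Grubbs catalyst, 3 mol%), CH2Cl2 (0.01 M), 40 °C
Reagents that add atoms: none
Why: Ring-closing metathesis of a vinyl ketone with a terminal alkene to a six-membered enone, driven by loss of ethylene; the neutral conditions keep the β-silyloxy enone from eliminating to the phenol.

Step 7
Reactants: 8 (5S)-5-[(tert-butyldimethylsilyl)oxy]cyclohex-2-en-1-one
Product: 10 (2R,3S,5S)-2-allyl-5-[(tert-butyldimethylsilyl)oxy]-3-(prop-1-en-2-yl)cyclohexan-1-one, via magnesium enolate 9 (not isolated)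
Conditions: isopropenylmagnesium bromide, CuBr·SMe2 (15 mol%), THF, −78 °C; then HMPA, allyl iodide, −78 → −20 °C
Reagents that add atoms: isopropenylmagnesium bromide, CC(=C)[Mg]Br; allyl iodide, C=CCI
Why: Copper-catalysed 1,4-addition enters anti to the 5-silyloxy group (known for this enone class), setting guaiane C5; the regiodefined enolate 9 is allylated trans to the new isopropenyl group, setting C1 (conjugate addition–enolate alkylation).

Step 8
Reactants: 10 (2R,3S,5S)-2-allyl-5-[(tert-butyldimethylsilyl)oxy]-3-(prop-1-en-2-yl)cyclohexan-1-one
Product: 11 (3aR,6S,7aS)-6-[(tert-butyldimethylsilyl)oxy]-1-methyl-3,3a,5,6,7,7a-hexahydro-4H-inden-4-one (guaiane locants: 10-ketone, 8-silyloxy, 3-ene; 1R,5S,8S)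
Conditions: RuCl2(=CHPh)(PCy3)(H2IMes) (5 mol%), CH2Cl2, 40 °C
Reagents that add atoms: none
Why: Ring-closing metathesis of the trans-diequatorial allyl and isopropenyl groups forms the trisubstituted C3=C4 alkene and the trans-fused five-membered ring; the neutral conditions leave the α-stereocentre C1 untouched.

Step 9
Reactants: 11 (3aR,6S,7aS)-6-[(tert-butyldimethylsilyl)oxy]-1-methyl-3,3a,5,6,7,7a-hexahydro-4H-inden-4-one
Product: 12 (3aS,5S,7S,7aR)-5-[(tert-butyldimethylsilyl)oxy]-3,7-dimethyl-3a,4,5,6,7,7a-hexahydro-1H-inden-7-ol (guaiane 1R,5S,8S,10S)
Conditions: MeMgBr, CeCl3, THF, −78 °C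
Reagents that add atoms: methylmagnesium bromide, C[Mg]Br
Why: The non-basic reagent from MeMgBr and CeCl3 adds without enolisation or β-elimination. In the locked chair the axial trajectory is blocked by the axial 8-silyloxy group and axial H-5, so methyl enters equatorially and the 10-hydroxyl ends axial on the face of H-5 (C10 = S).

Step 10
Reactants: 12 (3aS,5S,7S,7aR)-5-[(tert-butyldimethylsilyl)oxy]-3,7-dimethyl-3a,4,5,6,7,7a-hexahydro-1H-inden-7-ol
Product: 13 (3aS,5S,7S,7aR)-3,7-dimethyl-3a,4,5,6,7,7a-hexahydro-1H-indene-5,7-diol
Conditions: Bu4NF, THF, 0 °C → rt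
Reagents that add atoms: none
Why: Fluoride cleavage of the secondary silyl ether; the directing group has done its work and no stereocentre is touched.

Step 11
Reactants: 13 (3aS,5S,7S,7aR)-3,7-dimethyl-3a,4,5,6,7,7a-hexahydro-1H-indene-5,7-diol
Product: 14 (3aS,7S,7aR)-7-hydroxy-3,7-dimethyl-1,3a,4,6,7,7a-hexahydro-5H-inden-5-one
Conditions: Dess–Martin periodinane, NaHCO3, CH2Cl2, 0 °C → rt
Reagents that add atoms: none
Why: Dess–Martin oxidation takes the secondary alcohol and cannot touch the tertiary one; the buffered, non-basic medium avoids retro-aldol cleavage or dehydration of the β-hydroxy ketone.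

Step 12
Reactants: 14 (3aS,7S,7aR)-7-hydroxy-3,7-dimethyl-1,3a,4,6,7,7a-hexahydro-5H-inden-5-one
Product: 15 (3aS,7S,7aR)-3,7-dimethyl-7-[(triethylsilyl)oxy]-1,3a,4,6,7,7a-hexahydro-5H-inden-5-one (trans-fused 10-(triethylsilyloxy)-7-norguai-3-en-8-one; 1R,5S,10S)
Conditions: Et3SiOTf, 2,6-lutidine, CH2Cl2, −78 °C
Reagents that add atoms: triethylsilyl trifluoromethanesulfonate, CC[Si](CC)(CC)OS(=O)(=O)C(F)(F)F
Why: Silyl triflate with 2,6-lutidine silylates a hindered tertiary alcohol at −78 °C faster than it enolises the ketone; the ether blocks retro-aldol and O–H insertion in step 15 and later shields the face of H-5.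

Step 13
Reactants: 16 isobutyraldehyde
Product: 17 (2-methylpropylidene)hydrazine (isobutyraldehyde hydrazone)
Conditions: N2H4·H2O (4 equiv), EtOH, 0 °C → rt
Reagents that add atoms: hydrazine hydrate, NN.O
Why: Condensation of the aldehyde with hydrazine; the excess and inverse addition suppress azine formation.

Step 14
Reactants: 17 (2-methylpropylidene)hydrazine
Product: 18 1-diazo-2-methylpropane (cold titrated solution)
Conditions: (COCl)2, DMSO, CH2Cl2, −78 °C; then 17, Et3N, −78 °C; cold filtration and pH 7 wash; used at once
Reagents that add atoms: none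
Why: Swern-type dehydrogenation of a hydrazone with activated dimethyl sulfoxide gives the non-stabilised diazoalkane at low temperature; cold washing removes the amine salts that would poison the Lewis acid of step 15.

Step 15
Reactants: 15 (3aS,7S,7aR)-3,7-dimethyl-7-[(triethylsilyl)oxy]-1,3a,4,6,7,7a-hexahydro-5H-inden-5-one; 18 1-diazo-2-methylpropane
Product: 20 (1R,5S,7R,10S)-10-[(triethylsilyl)oxy]guai-3-en-8-one, via diazonium alkoxide adduct 19 (not isolated)
Conditions: Sc(OTf)3 (10 mol%), CH2Cl2–toluene, −78 °C, slow addition of 18
Reagents that add atoms: none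
Why: Sc(OTf)3 activates the C8 carbonyl, the diazo carbon of 18 adds to give the diazonium alkoxide 19, and the ring bond antiperiplanar to the departing N2 shifts to the new carbon as the carbonyl re-forms (Lewis acid-catalysed diazoalkane–ketone homologation of the Tiffeneau–Demjanov/Büchner–Curtius–Schlotterbeck type; closest known case: Sc(OTf)3-catalysed insertion of alkyldiazomethanes into cyclohexanones). The seven-membered ring is not closed by cyclisation: it arises by 1,2-shift ring expansion of the six-membered ketone, C7–C8 forming in the addition and C6–C7 in the migration. The selectivity the step needs is migration of C6 rather than C9; C9 is neopentylic, feels the inductive pull of the C10 silyloxy group, and its shift would wedge the isopropyl-bearing carbon against the quaternary centre, so the unencumbered C6 methylene should move. A second insertion is not expected because the α-branched cycloheptanone is a poorer electrophile than 15; slow addition at −78 °C limits epoxide and azine formation, and the isolated alkene and tertiary silyl ether are inert to both partners. The new stereocentre C7 is set by the face of the diazo carbon that adds, since the shift is stereospecific at that carbon; this kinetic preference cannot be predicted with confidence and the ketone does not epimerise under the Lewis acid. The 7R configuration drawn for 20 is therefore not relied on here: step 16 is run under conditions that epimerise C7, so the route converges whatever the composition at C7.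

Step 16
Reactants: 20 (1R,5S,7R,10S)-10-[(triethylsilyl)oxy]guai-3-en-8-one
Product: 21 (1R,5S,7R,8R,10S)-10-[(triethylsilyl)oxy]guai-3-en-8-ol
Conditions: H2 (8 atm), trans-RuCl2[(S)-binap][(R,R)-dpen] (1 mol%), KOt-Bu (5 mol%), i-PrOH, 25 °C
Reagents that add atoms: none
Why: Noyori-type ketone hydrogenation under dynamic kinetic conditions: the catalytic base epimerises C7 through the enolate, so ketone of either C7 configuration is funnelled through 20, in which the face of H-1 of the C8 carbonyl is anti to both the C7 isopropyl and the C10 silyloxy group, and hydride delivery there gives the cis 7R,8R alcohol. The complex reduces C=O and leaves the alkene; the catalyst antipode is chosen by analogy with the cis-selective dynamic reduction of 2-isopropylcyclohexanone and is to be confirmed on the substrate.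

Step 17
Reactants: 21 (1R,5S,7R,8R,10S)-10-[(triethylsilyl)oxy]guai-3-en-8-ol; 22 3,4-dimethoxybenzoyl chloride (veratroyl chloride)
Product: 23 (1R,5S,7R,8R,10S)-10-[(triethylsilyl)oxy]guai-3-en-8-yl 3,4-dimethoxybenzoate
Conditions: Et3N, DMAP, CH2Cl2, 0 → 40 °C
Reagents that add atoms: none
Why: DMAP-catalysed acylation of the only free hydroxyl; no alkoxide is generated, so the silyl group should not migrate from O10 to O8.

Step 18
Reactants: 23 (1R,5S,7R,8R,10S)-10-[(triethylsilyl)oxy]guai-3-en-8-yl 3,4-dimethoxybenzoate
Product: 24 (1R,3R,4S,5S,7R,8R,10S)-3,4-epoxy-10-[(triethylsilyl)oxy]guaian-8-yl 3,4-dimethoxybenzoate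
Conditions: m-CPBA, NaHCO3, CH2Cl2, 0 °C
Reagents that add atoms: 3-chloroperoxybenzoic acid, OOC(=O)c1cccc(Cl)c1
Why: Prilezhaev epoxidation of the only alkene; the triethylsilyloxy, veratroyloxy and isopropyl groups all lie on the face of H-5, the first of them under the cyclopentene, so the peracid should enter from the face of H-1 and set C3 (R) and C4 (S). Bicarbonate protects the acid-sensitive epoxide.

Step 19
Reactants: 24 (1R,3R,4S,5S,7R,8R,10S)-3,4-epoxy-10-[(triethylsilyl)oxy]guaian-8-yl 3,4-dimethoxybenzoate
Product: 25 (1R,3R,4S,5S,7R,8R,10S)-3,4-epoxy-10-hydroxyguaian-8-yl 3,4-dimethoxybenzoate (target, CNP0304846.1)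
Conditions: Bu4NF, AcOH (1:1), THF, 0 °C → rt
Reagents that add atoms: none
Why: Fluoride cleavage of the tertiary triethylsilyl ether; acetic acid keeps the liberated C10 oxygen protonated, so neither acyl transfer from O8 nor backside opening of the epoxide at C3 should start.

## Compound list

1 | ethyl (3R)-4-chloro-3-hydroxybutanoate | CCOC(=O)C[C@@H](O)CCl | starting material
2 | ethyl 2-[(2R)-oxiran-2-yl]acetate | CCOC(=O)C[C@@H]1CO1 | intermediate
3 | ethyl (3S)-3-hydroxyhex-5-enoate | CCOC(=O)C[C@@H](O)CC=C | intermediate
4 | ethyl (3S)-3-[(tert-butyldimethylsilyl)oxy]hex-5-enoate | CCOC(=O)C[C@@H](O[Si](C)(C)C(C)(C)C)CC=C | intermediate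
5 | (3S)-3-[(tert-butyldimethylsilyl)oxy]-N-methoxy-N-methylhex-5-enamide | CON(C)C(=O)C[C@@H](O[Si](C)(C)C(C)(C)C)CC=C | intermediate
6 | bromomagnesium (5S)-5-[(tert-butyldimethylsilyl)oxy]-3-[methoxy(methyl)amino]octa-1,7-dien-3-olate (C3 as formed) | C=CC(O[Mg]Br)(N(C)OC)C[C@@H](O[Si](C)(C)C(C)(C)C)CC=C | intermediate (not isolated)
7 | (5S)-5-[(tert-butyldimethylsilyl)oxy]octa-1,7-dien-3-one | C=CC(=O)C[C@@H](O[Si](C)(C)C(C)(C)C)CC=C | intermediate
8 | (5S)-5-[(tert-butyldimethylsilyl)oxy]cyclohex-2-en-1-one | O=C1C=CC[C@H](O[Si](C)(C)C(C)(C)C)C1 | intermediate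
9 | bromomagnesium (3S,5S)-5-[(tert-butyldimethylsilyl)oxy]-3-(prop-1-en-2-yl)cyclohex-1-en-1-olate | Br[Mg]OC1=C[C@@H](C(C)=C)C[C@H](O[Si](C)(C)C(C)(C)C)C1 | intermediate (not isolated)
10 | (2R,3S,5S)-2-allyl-5-[(tert-butyldimethylsilyl)oxy]-3-(prop-1-en-2-yl)cyclohexan-1-one | O=C1[C@H](CC=C)[C@@H](C(C)=C)C[C@H](O[Si](C)(C)C(C)(C)C)C1 | intermediate
11 | (3aR,6S,7aS)-6-[(tert-butyldimethylsilyl)oxy]-1-methyl-3,3a,5,6,7,7a-hexahydro-4H-inden-4-one | O=C1C[C@@H](O[Si](C)(C)C(C)(C)C)C[C@@H]2C(C)=CC[C@@H]12 | intermediate
12 | (3aS,5S,7S,7aR)-5-[(tert-butyldimethylsilyl)oxy]-3,7-dimethyl-3a,4,5,6,7,7a-hexahydro-1H-inden-7-ol | C[C@]1(O)C[C@@H](O[Si](C)(C)C(C)(C)C)C[C@@H]2C(C)=CC[C@@H]12 | intermediate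
13 | (3aS,5S,7S,7aR)-3,7-dimethyl-3a,4,5,6,7,7a-hexahydro-1H-indene-5,7-diol | C[C@]1(O)C[C@@H](O)C[C@@H]2C(C)=CC[C@@H]12 | intermediate
14 | (3aS,7S,7aR)-7-hydroxy-3,7-dimethyl-1,3a,4,6,7,7a-hexahydro-5H-inden-5-one | O=C1C[C@](C)(O)[C@@H]2CC=C(C)[C@H]2C1 | intermediate
15 | (3aS,7S,7aR)-3,7-dimethyl-7-[(triethylsilyl)oxy]-1,3a,4,6,7,7a-hexahydro-5H-inden-5-one | O=C1C[C@](C)(O[Si](CC)(CC)CC)[C@@H]2CC=C(C)[C@H]2C1 | intermediate
16 | isobutyraldehyde | CC(C)C=O | starting material
17 | (2-methylpropylidene)hydrazine | CC(C)C=NN | intermediate
18 | 1-diazo-2-methylpropane | CC(C)C=[N+]=[N-] | intermediate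
19 | 1-[(3aS,7S,7aR)-3,7-dimethyl-5-oxido-7-[(triethylsilyl)oxy]-3a,4,5,6,7,7a-hexahydro-1H-inden-5-yl]-2-methylpropane-1-diazonium (scandium-bound in the flask and written as the inner salt; the two new centres as formed) | CC(C)C([N+]#N)C1([O-])C[C@](C)(O[Si](CC)(CC)CC)[C@@H]2CC=C(C)[C@H]2C1 | intermediate (not isolated)
20 | (1R,5S,7R,10S)-10-[(triethylsilyl)oxy]guai-3-en-8-one | O=C1C[C@](C)(O[Si](CC)(CC)CC)[C@@H]2CC=C(C)[C@H]2C[C@@H]1C(C)C | intermediate
21 | (1R,5S,7R,8R,10S)-10-[(triethylsilyl)oxy]guai-3-en-8-ol | O[C@@H]1C[C@](C)(O[Si](CC)(CC)CC)[C@@H]2CC=C(C)[C@H]2C[C@@H]1C(C)C | intermediate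
22 | 3,4-dimethoxybenzoyl chloride | COc1ccc(C(Cl)=O)cc1OC | starting material
23 | (1R,5S,7R,8R,10S)-10-[(triethylsilyl)oxy]guai-3-en-8-yl 3,4-dimethoxybenzoate | COc1ccc(C(=O)O[C@@H]2C[C@](C)(O[Si](CC)(CC)CC)[C@@H]3CC=C(C)[C@H]3C[C@@H]2C(C)C)cc1OC | intermediate
24 | (1R,3R,4S,5S,7R,8R,10S)-3,4-epoxy-10-[(triethylsilyl)oxy]guaian-8-yl 3,4-dimethoxybenzoate | COc1ccc(C(=O)O[C@@H]2C[C@](C)(O[Si](CC)(CC)CC)[C@@H]3C[C@H]4O[C@@]4(C)[C@H]3C[C@@H]2C(C)C)cc1OC | intermediate
25 | (1R,3R,4S,5S,7R,8R,10S)-3,4-epoxy-10-hydroxyguaian-8-yl 3,4-dimethoxybenzoate | COc1ccc(C(=O)O[C@@H]2C[C@](C)(O)[C@@H]3C[C@H]4O[C@@]4(C)[C@H]3C[C@@H]2C(C)C)cc1OC | target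

## Step count and least certain steps

Total step count: 19. Longest linear sequence: 17 (steps 1–12 and 15–19); steps 13 and 14 are the side branch to 18.

**Step 15 (key step).** The most likely failure is loss of regiocontrol in the migration (C9 competing with C6), followed by epoxide formation from the adduct or consumption of the diazoalkane by the Lewis acid. Low stereocontrol at C7 is tolerated, because step 16 epimerises that centre. Fallback: setting out from 15, the α-lithio selenide obtained by selenium–lithium exchange on 2-methyl-1,1-bis(phenylselanyl)propane with n-BuLi is added to the ketone at −78 °C. This gives the β-hydroxy selenide (3aS,7S,7aR)-3,7-dimethyl-5-[2-methyl-1-(phenylselanyl)propyl]-7-[(triethylsilyl)oxy]-3a,4,5,6,7,7a-hexahydro-1H-inden-5-ol F1. AgBF4 on alumina then ionises the C–Se bond with concerted shift of a ring bond (semipinacol ring enlargement). Addition and migration are decoupled, and the more cationic transition state should discriminate more strongly against the electron-poor C9. The fallback returns to the route at 20, whose C7 is again secured in step 16.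

**Step 16.** The most likely failures are E1cB loss of the C10 silyloxy group from the C9 enolate under the basic conditions, and C7 epimerisation too slow to feed the reduction. Fallback: setting out from 15, BF3·OEt2-promoted insertion of allyl 2-diazo-3-methylbutanoate F2 (from L-valine allyl ester and isoamyl nitrite) gives the β-keto ester allyl (1R,5S,10S)-8-oxo-10-[(triethylsilyl)oxy]guai-3-ene-7-carboxylate F3. Decarboxylative protonation with Pd(OAc)2, a 4-tert-butyl phosphinooxazoline ligand and formic acid (Tsuji type) generates the C7 enolate regiospecifically without base and protonates it, the ligand antipode selecting the 7R ketone 20 as a single epimer. Reduction of this ketone with LiBH(s-Bu)3 at −78 °C, from the face anti to both flanking groups, returns to the route at 21.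

**Step 7.** The most likely failure is proton transfer within the magnesium enolate before it is alkylated, leading to β-elimination of the silyloxy group or to over-alkylation. Fallback: setting out from 8, the conjugate addition is run with Me3SiCl present and the silyl enol ether tert-butyldimethyl{[(1S,5S)-5-(prop-1-en-2-yl)-3-(trimethylsilyloxy)cyclohex-3-en-1-yl]oxy}silane F4 is isolated. MeLi then releases the lithium enolate regiospecifically and allyl iodide/HMPA alkylates it, returning to the route at 10.

**Step 18.** The most likely failure is poor facial selectivity, since the two faces of the cyclopentene are differentiated only by groups on the neighbouring ring. Fallback: setting out from 23, N-bromosuccinimide in aqueous 1,2-dimethoxyethane gives the bromohydrin (1R,3S,4S,5S,7R,8R,10S)-3-bromo-4-hydroxy-10-[(triethylsilyl)oxy]guaian-8-yl 3,4-dimethoxybenzoate F5. The bromonium ion forms on the face the peracid prefers and water enters C4 from the other. Cs2CO3 in acetonitrile closes the epoxide, which ends on the face opposite to that reached by direct epoxidation; the fallback returns at 24.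

**Step 19.** The most likely failures are transannular opening of the epoxide by the liberated C10 oxygen and acyl transfer from O8 to O10 during desilylation. Fallback: setting out from 23, the silyl ether is removed first with HF·pyridine in THF/pyridine to give (1R,5S,7R,8R,10S)-10-hydroxyguai-3-en-8-yl 3,4-dimethoxybenzoate F6. The alkene is then epoxidised last with dimethyldioxirane in acetone at −20 °C under neutral conditions, where hydrogen-bond direction by the free 10-hydroxyl should be weaker than with a peracid in CH2Cl2, returning to the route at 25.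

## Further compounds

F1 | step 15 | (3aS,7S,7aR)-3,7-dimethyl-5-[2-methyl-1-(phenylselanyl)propyl]-7-[(triethylsilyl)oxy]-3a,4,5,6,7,7a-hexahydro-1H-inden-5-ol (new centres as formed) | CC(C)C([Se]c1ccccc1)C1(O)C[C@](C)(O[Si](CC)(CC)CC)[C@@H]2CC=C(C)[C@H]2C1
F2 | step 16 | allyl 2-diazo-3-methylbutanoate | C=CCOC(=O)C(=[N+]=[N-])C(C)C
F3 | step 16 | allyl (1R,5S,10S)-8-oxo-10-[(triethylsilyl)oxy]guai-3-ene-7-carboxylate (C7 as formed) | O=C1C[C@](C)(O[Si](CC)(CC)CC)[C@@H]2CC=C(C)[C@H]2CC1(C(C)C)C(=O)OCC=C
F4 | step 7 | tert-butyldimethyl{[(1S,5S)-5-(prop-1-en-2-yl)-3-(trimethylsilyloxy)cyclohex-3-en-1-yl]oxy}silane | C=C(C)[C@H]1C[C@H](O[Si](C)(C)C(C)(C)C)CC(O[Si](C)(C)C)=C1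
F5 | step 18 | (1R,3S,4S,5S,7R,8R,10S)-3-bromo-4-hydroxy-10-[(triethylsilyl)oxy]guaian-8-yl 3,4-dimethoxybenzoate | COc1ccc(C(=O)O[C@@H]2C[C@](C)(O[Si](CC)(CC)CC)[C@@H]3C[C@H](Br)[C@@](C)(O)[C@H]3C[C@@H]2C(C)C)cc1OC
F6 | step 19 | (1R,5S,7R,8R,10S)-10-hydroxyguai-3-en-8-yl 3,4-dimethoxybenzoate | COc1ccc(C(=O)O[C@@H]2C[C@](C)(O)[C@@H]3CC=C(C)[C@H]3C[C@@H]2C(C)C)cc1OC
A1 | alternative 1 | (5R,6R)-5-[(tert-butyldimethylsilyl)oxy]-6-isopropyl-3-methyldeca-1,2-dien-8-yne | CC#CC[C@H](C(C)C)[C@H](O[Si](C)(C)C(C)(C)C)CC(C)=C=C
A2 | alternative 1 | 8-(tert-butyldimethylsilyloxy)guaia-1(10),4-dien-3-one | O=C1CC2=C(C)C[C@@H](O[Si](C)(C)C(C)(C)C)[C@@H](C(C)C)CC2=C1C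
A3 | alternative 2 | cis-fused 1-(methanesulfonyloxy)-3-oxoeudesman-8-yl 3,4-dimethoxybenzoate 3-ethylene ketal | COc1ccc(C(=O)O[C@@H]2C[C@@]3(C)[C@H](OS(C)(=O)=O)CC4(OCCO4)[C@H](C)[C@H]3C[C@@H]2C(C)C)cc1OC
A4 | alternative 2 | trans-fused 10-hydroxy-3-oxoguaian-8-yl 3,4-dimethoxybenzoate 3-ethylene ketal | COc1ccc(C(=O)O[C@@H]2C[C@](C)(O)[C@@H]3CC4(OCCO4)[C@H](C)[C@H]3C[C@@H]2C(C)C)cc1OC
A5 | alternative 3 | 1-diazo-4-(5-isopropyl-4-methoxy-2-methylphenyl)butan-2-one | [N-]=[N+]=CC(=O)CCc1cc(C(C)C)c(OC)cc1C
A6 | alternative 3 | 7-isopropyl-6-methoxy-4-methyl-3,8a-dihydroazulen-1(2H)-one | O=C1CCC2=C(C)C=C(OC)C(C(C)C)=C[C@H]12
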